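The numbers in the tables are calculated with made-up constants, and the scatter is random.

The flask holds 20 mM of free monomer, 2.00 mM of protic impurity and 0.20 mM of initiator, and I want the average chain length, counting every chain begun.

all flasks: free monomer 0.020 M

| flask | protic impurity | initiator | remark | time |
|---|---|---|---|---|
| alder | 2 mM | 0.10 mM | run made earlier |  |
| larch | 2 mM | 0.15 mM | run made earlier |  |
| cedar | 4 mM | 0.20 mM | run made earlier |  |
| flask | 2.00 mM | 0.20 mM |  | 40 h |

- alder (time / h: monomer in chains / %, free monomer / %): 2.00: 7.0, 84.6; 3.00: 9.9, 80.6; 4.00: 11.7, 77.1; 6.00: 18.5, 71.5; 10.0: 30.9, 59.5; 15.0: 43.0, 47.8; 25.0: 58.6, 31.1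
- larch (time / h: monomer in chains / %, free monomer / %): 2.00: 8.8, 83.8; 3.00: 13.5, 75.8; 4.00: 19.7, 71.4; 6.00: 28.0, 62.5; 10.0: 42.9, 47.7; 15.0: 56.4, 34.8; 25.0: 71.8, 16.3
- cedar (time / h: monomer in chains / %, free monomer / %): 2.00: 10.7, 68.6; 6.00: 30.0, 50.9; 12.0: 50.4, 28.7; 15.0: 55.5, 23.6; 25.0: 70.4, 9.2

(readings scatter by 1 percentage point)

- the average divides the monomer in chains by the number of chains begun, living and dead together
- the numbers in the tables scatter by 1 percentage point (one standard deviation)
- steps that have been proposed: free monomer + initiator -> living end + monomer in chains; free monomer + living end -> monomer in chains + living end; protic impurity + free monomer -> quenched substrate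
- the earlier runs do not show the number of chains; that part of a forecast is a guess

1. whether the average number of monomer units in a chain (chains begun, living or dead) reaches 40 by 40 h (yes / no)
2. average number of monomer units in a chain (chains begun, living or dead) at 40 h

I sort the earlier runs by time scale. Quenching comes first. In cedar, the monomer missing from free monomer plus monomer in chains reads 20.7 % at 2.00 h and 20.4 % at 25.0 h, against an impurity charge of 20.0 % of the monomer, so I take one monomer lost per impurity molecule.

Growth is slower. From 6.00 h to 25.0 h, free monomer decays at 0.0438 h⁻¹ in alder and 0.0900 h⁻¹ in cedar. Divided by the initiator charged, these agree within the scatter, although cedar has twice the impurity. So I freeze the living ends at the initiator charge, which makes growth pseudo-first-order, with growth constant κ, the decay rate per initiator charged, 7.40 M⁻¹ min⁻¹.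

Larch, left out of κ, tests it: at 25.0 h I reckon 73.0 % in chains and read 71.8 %.

The readings do not count chains, so one chain per initiator is my guess. With c for a charge, the length is the ceiling (cM − cH)/cN times the part of growth finished. For the flask, the ceiling is 90.0 and the rate is 0.0888 h⁻¹, so I expect 87.4 at 40 h. With the living ends frozen at their full charge from time zero, which passes over the time initiation takes, I estimate that the length passes 40 near 6.62 h; the estimate is rough, but it stands well before 40 h.

The forecast answers yes with 86, against my 87.4, adding “Undetected transfer would add chains and lower this, so the range is skewed low”.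

The flask gives yes and 87.3.

    free monomer + initiator → living end + monomer in chains (k = 1.20 M⁻¹ min⁻¹)
    free monomer + living end → monomer in chains + living end, rate k2*[living end]*[free monomer] (k = 7.40 M⁻¹ min⁻¹)
    protic impurity + free monomer → quenched substrate (k = 2.40 M⁻¹ min⁻¹)

In the flask, half of the quenching up to 40 h is done by 0.249 h and half of the growth by 8.23 h, far later, and quenched substrate stands at 10.0 % of the monomer charged at 4.00 h and at 10.0 % at 40.0 h. Starting from the 16.1 % of free monomer at 20.0 h, κ gives 2.73 % at 40 h, and the flask holds 2.73 %.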